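The ten-membered carbocycle is closed at C1–C10 (germacrane numbering: C1 the oxirane CH, C10 the oxirane C–CH3), the bond this ring shares with its oxirane, because an epoxide C–C bond is a masked olefin. Ring-closing metathesis of a seco precursor with a C1 vinyl and a C10 isopropenyl terminus, which already carries the trans-fused α-methylene lactone, the Z-C4=C5 olefin and both esters, should form C1=C10 as the Z olefin that a ten-membered ring prefers. syn-Dihydroxylation and invertive closure at C1 then turn this Z olefin stereospecifically into the trans epoxide. The C6–C7–C8 triad comes from an Evans aldol–lactonisation and a Brown methallylation, C3 from a Brown allylation.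

Key step: step 16

Remark: germacrane numbering is used throughout (C3 isovalerate carbon, C4=C5 Z olefin, C6 lactone O–CH, C7 ring-fusion CH, C8 epoxy-ester carbon, C11=C13 exocyclic methylene, C12 lactone carbonyl); α and β are the faces of the flat ten-membered ring with H7 on α, so the target is the 1β,10α-epoxide with 3β and 8β esters, (1R,3S,6R,7R,8R,10R), and its side-chain epoxy acid is (2S,3R).

Step 1
Reactants: 1 3-methylfuran-2(5H)-one
Product: 2 3-methyl-2,5-dihydrofuran-2-ol
Conditions: iBu2AlH (1.05 equiv), CH2Cl2, −78 °C; H2O work-up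
Reagents that add atoms: none
Why: Partial reduction of the lactone to the lactol by iBu2AlH at low temperature, where the tetrahedral aluminium hemiacetal survives until work-up; the ring locks the future C4=C5 olefin as Z.

Step 2
Reactants: 2 3-methyl-2,5-dihydrofuran-2-ol
Product: 3 (2Z,4S)-3-methylhepta-2,6-diene-1,4-diol
Conditions: (−)-Ipc2B(allyl) (from (+)-α-pinene, 2.2 equiv), Et2O, −78 °C to rt; then NaOH, H2O2, 0 °C
Reagents that add atoms: (−)-B-allyldiisopinocampheylborane, C=CCB([C@@H]1C[C@@H]2C[C@H]([C@H]1C)C2(C)C)[C@@H]1C[C@@H]2C[C@H]([C@H]1C)C2(C)C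
Why: Brown allylboration of the open (Z)-hydroxy-enal tautomer of the lactol through a closed chair transition state, in which the isopinocampheyl groups direct the allyl group to the Si face of the aldehyde and so set the S carbinol centre C3.

Step 3
Reactants: 3 (2Z,4S)-3-methylhepta-2,6-diene-1,4-diol
Product: 4 (2Z,4S)-3-methyl-1,4-bis(triethylsilyloxy)hepta-2,6-diene
Conditions: Et3SiCl (2.4 equiv), imidazole, DMF, 0 °C
Reagents that add atoms: chlorotriethylsilane, CC[Si](Cl)(CC)CC
Why: Imidazole-promoted silyl ether formation at both hydroxyls, with no stereocentre touched.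

Step 4
Reactants: 4 (2Z,4S)-3-methyl-1,4-bis(triethylsilyloxy)hepta-2,6-diene
Product: 5 (2Z,4S)-3-methyl-4-(triethylsilyloxy)hepta-2,6-dienal
Conditions: (COCl)2, DMSO, CH2Cl2, −78 to −30 °C; then Et3N, −78 to 0 °C
Reagents that add atoms: none
Why: Swern oxidation, in which the chlorodimethylsulfonium ion cleaves the unhindered primary triethylsilyl ether selectively and oxidises it in place to the aldehyde while the secondary silyl ether stays; low temperature and short base contact should preserve the Z enal.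

Step 5
Reactants: 6 (S)-4-benzyl-1,3-oxazolidin-2-one; 7 methyl 4-chloro-4-oxobutanoate
Product: 8 methyl 4-[(4S)-4-benzyl-2-oxo-1,3-oxazolidin-3-yl]-4-oxobutanoate
Conditions: n-BuLi, THF, −78 °C; then 7, −78 to 0 °C
Reagents that add atoms: none
Why: N-Acylation of the lithiated oxazolidinone by the acid chloride, which is far more electrophilic than the methyl ester.

Step 6
Reactants: 8 methyl 4-[(4S)-4-benzyl-2-oxo-1,3-oxazolidin-3-yl]-4-oxobutanoate; 5 (2Z,4S)-3-methyl-4-(triethylsilyloxy)hepta-2,6-dienal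
Product: 10 trans-lactone imide (6R,7S), via aldol adduct 9 (not isolated)
Conditions: Bu2BOTf, iPr2NEt, CH2Cl2, −78 to 0 °C; 5, −78 to 0 °C; H2O2, pH 7 buffer, MeOH; then PPTS (cat.), 4 Å molecular sieves, toluene, 50 °C
Reagents that add atoms: none
Why: Evans syn-aldol reaction, in which the Z boron enolate of the imide adds to the enal through a chair transition state on the enolate face away from the benzyl group and sets C6 (R) and C7 as the syn pair, after which the new hydroxyl lactonises onto the methyl ester to the trans-4,5-disubstituted γ-lactone.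

Step 7
Reactants: 10 trans-lactone imide
Product: 11 S-ethyl thioester of the lactone acid
Conditions: EtSH, n-BuLi, THF, −78 to 0 °C; H2O work-up
Reagents that add atoms: ethanethiol (as LiSEt), CCS
Why: Thiolate cleavage of the exocyclic imide carbonyl (transthioesterification) releases the auxiliary and leaves the lactone and C7 unchanged.

Step 8
Reactants: 11 S-ethyl thioester
Product: 12 lactone aldehyde (C8 formyl)
Conditions: Et3SiH, Pd/C (cat.), acetone, rt
Reagents that add atoms: none
Why: Fukuyama reduction (C–S oxidative addition, Si–H transmetalation, reductive elimination) converts the thioester into the aldehyde without touching the lactone, and the neutral conditions should keep the epimerisable C7 centre.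

Step 9
Reactants: 12 lactone aldehyde
Product: 13 (8R)-homoallylic alcohol
Conditions: (+)-Ipc2BOMe (from (−)-α-pinene), CH2=C(CH3)CH2MgCl, Et2O, 0 °C to rt; then 12, −78 °C; H2O2, pH 7 buffer
Reagents that add atoms: 2-methylallylmagnesium chloride, C=C(C)C[Mg]Cl
Why: Brown methallylboration through a chair transition state, in which the reagent from (−)-α-pinene delivers the 2-methylallyl group to the Re face of the aldehyde and sets the R carbinol centre C8 under reagent control.

Step 10
Reactants: 13 (8R)-homoallylic alcohol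
Product: 16 α-methylene lactone alcohol, via Mannich base 14 (not isolated), via methiodide 15 (not isolated)
Conditions: LiN(iPr)2 (2.3 equiv), THF, −78 °C; [CH2=NMe2]I, −78 °C to rt; H2O; MeI, MeOH, rt; NaHCO3, CH2Cl2/H2O
Reagents that add atoms: N,N-dimethylmethyleneiminium iodide, C=[N+](C)C.[I-]
Why: Eschenmoser methylenation, in which the lactone enolate (the C8 alkoxide rides along as the dianion) is aminomethylated and N-methylation followed by E1cB loss of trimethylamine gives the exocyclic olefin, with C6, C7 and C8 unaffected.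

Step 11
Reactants: 17 (E)-2-methylbut-2-en-1-ol
Product: 18 [(2R,3R)-2,3-dimethyloxiran-2-yl]methanol
Conditions: Ti(OiPr)4 (cat.), D-(−)-diethyl tartrate (cat.), tBuOOH, 4 Å molecular sieves, CH2Cl2, −20 °C
Reagents that add atoms: tert-butyl hydroperoxide, CC(C)(C)OO
Why: Sharpless asymmetric epoxidation, in which the D-(−)-tartrate titanium complex delivers oxygen to the olefin face that gives the (2R,3R)-epoxy alcohol, and the E olefin places the two methyl groups cis on the oxirane.

Step 12
Reactants: 18 [(2R,3R)-2,3-dimethyloxiran-2-yl]methanol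
Product: 19 (2S,3R)-2,3-dimethyloxirane-2-carboxylic acid
Conditions: RuCl3 (cat.), NaIO4, MeCN/EtOAc/H2O, rt
Reagents that add atoms: water, O
Why: Catalytic RuO4 oxidation of the primary alcohol to the acid through the aldehyde hydrate, which leaves the oxirane intact; the descriptor at C2 changes only because the priorities change.

Step 13
Reactants: 16 α-methylene lactone alcohol; 19 (2S,3R)-2,3-dimethyloxirane-2-carboxylic acid
Product: 20 C8 epoxy ester (C3 silyl ether)
Conditions: DCC, DMAP (cat.), CH2Cl2, 0 °C to rt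
Reagents that add atoms: none
Why: Steglich esterification of the secondary C8 hydroxyl through the O-acylisourea and acylpyridinium, with retention at C8 and at both oxirane carbons.

Step 14
Reactants: 20 C8 epoxy ester (C3 silyl ether)
Product: 21 C3 alcohol
Conditions: HF·pyridine, pyridine, THF, 0 °C
Reagents that add atoms: none
Why: Fluoride-driven cleavage of the triethylsilyl ether under buffered conditions that the esters, the α-methylene lactone and the electron-poor oxirane should tolerate.

Step 15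
Reactants: 21 C3 alcohol
Product: 22 seco diester (C1 vinyl, C10 isopropenyl)
Conditions: 3-methylbutanoic anhydride, Et3N, DMAP (cat.), CH2Cl2, 0 °C
Reagents that add atoms: 3-methylbutanoic anhydride, CC(C)CC(=O)OC(=O)CC(C)C
Why: DMAP-catalysed acylation of the allylic C3 hydroxyl with retention of configuration.

Step 16
Reactants: 22 seco diester (C1 vinyl, C10 isopropenyl)
Product: 23 (1(10)Z,4Z)-ten-membered triene lactone
Conditions: second-generation Grubbs catalyst RuCl2(=CHPh)(H2IMes)(PCy3) (15 mol %), 1,4-benzoquinone (30 mol %), toluene (1 mM), 80 °C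
Reagents that add atoms: none
Why: The ruthenium benzylidene initiates at the monosubstituted C1 vinyl group, the new alkylidene adds across the 1,1-disubstituted C10 isopropenyl olefin to a ruthenacyclobutane, and cycloreversion leaves the C1=C10 double bond and releases ethene. The closest known reaction type is ring-closing metathesis to medium carbocycles, including ten-membered germacranolide rings that carry an α-methylene lactone. The one ring closed is the ten-membered carbocycle, by ring-closing olefin metathesis between its two terminal olefins at C1 and C10. No stereocentre is formed; the olefin geometry is controlled by ring strain, a cis-cyclodecene being markedly less strained than the trans isomer, so the Z olefin that steps 17 and 18 require should dominate. The step needs cyclisation to win over oligomerisation and one pair among four olefins to react: the Z-C4=C5 bond folds the C1–C3 arm back toward the lactone and the lactone restricts rotation about C6–C7, high dilution disfavours dimers, and the trisubstituted C4=C5 and electron-poor C11=C13 olefins do not engage the catalyst.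

Step 17
Reactants: 23 (1(10)Z,4Z)-ten-membered triene lactone
Product: 24 (1S,10R)-1α,10α-diol
Conditions: OsO4 (5 mol %), N-methylmorpholine N-oxide, acetone/H2O, 0 °C
Reagents that add atoms: osmium tetroxide, O=[Os](=O)(=O)=O; N-methylmorpholine N-oxide, C[N+]1([O-])CCOCC1; water, O
Why: Catalytic OsO4 dihydroxylation by suprafacial [3+2] addition to the most electron-rich olefin, expected on the α face anti to the two β-acyloxy groups at C3 and C8 that flank it, gives the (1S,10R) cis-diol, while the C4=C5 olefin (two allylic C–O bonds) and the acrylate-type C11=C13 olefin react more slowly.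

Step 18
Reactants: 24 (1S,10R)-1α,10α-diol
Product: 26 target CNP0167461.3, via mesylate 25 (not isolated)
Conditions: MsCl (1.1 equiv), Et3N, CH2Cl2, −20 °C; then DBU, 0 °C to rt
Reagents that add atoms: none
Why: Selective mesylation of the secondary C1 hydroxyl and intramolecular Williamson closure (3-exo-tet SN2) by the tertiary C10 oxygen invert C1 to R and retain C10, which converts the syn-diol of the Z olefin into the trans 1β,10α-epoxide.

Compound list

1 | 3-methylfuran-2(5H)-one | CC1=CCOC1=O | starting material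
2 | 3-methyl-2,5-dihydrofuran-2-ol (lactol, anomers) | CC1=CCOC1O | intermediate
3 | (2Z,4S)-3-methylhepta-2,6-diene-1,4-diol | OC/C=C(/C)[C@@H](O)CC=C | intermediate
4 | (2Z,4S)-3-methyl-1,4-bis(triethylsilyloxy)hepta-2,6-diene | CC[Si](CC)(CC)OC/C=C(/C)[C@@H](O[Si](CC)(CC)CC)CC=C | intermediate
5 | (2Z,4S)-3-methyl-4-(triethylsilyloxy)hepta-2,6-dienal | O=C/C=C(/C)[C@@H](O[Si](CC)(CC)CC)CC=C | intermediate
6 | (S)-4-benzyl-1,3-oxazolidin-2-one | O=C1N[C@@H](Cc2ccccc2)CO1 | starting material
7 | methyl 4-chloro-4-oxobutanoate | COC(=O)CCC(Cl)=O | starting material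
8 | methyl 4-[(4S)-4-benzyl-2-oxo-1,3-oxazolidin-3-yl]-4-oxobutanoate | COC(=O)CCC(=O)N1[C@@H](Cc2ccccc2)COC1=O | intermediate
9 | methyl (3S,4R,5Z,7S)-3-[(4S)-4-benzyl-2-oxo-1,3-oxazolidine-3-carbonyl]-4-hydroxy-6-methyl-7-(triethylsilyloxy)deca-5,9-dienoate (syn-aldol adduct) | COC(=O)C[C@H](C(=O)N1[C@@H](Cc2ccccc2)COC1=O)[C@H](O)/C=C(/C)[C@@H](O[Si](CC)(CC)CC)CC=C | intermediate
10 | (4S)-4-benzyl-3-{(2R,3S)-2-[(1Z,3S)-2-methyl-3-(triethylsilyloxy)hexa-1,5-dien-1-yl]-5-oxooxolane-3-carbonyl}-1,3-oxazolidin-2-one (trans-lactone imide) | O=C1C[C@H](C(=O)N2[C@@H](Cc3ccccc3)COC2=O)[C@@H](/C=C(/C)[C@@H](O[Si](CC)(CC)CC)CC=C)O1 | intermediate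
11 | S-ethyl (2R,3S)-2-[(1Z,3S)-2-methyl-3-(triethylsilyloxy)hexa-1,5-dien-1-yl]-5-oxooxolane-3-carbothioate | O=C1C[C@H](C(=O)SCC)[C@@H](/C=C(/C)[C@@H](O[Si](CC)(CC)CC)CC=C)O1 | intermediate
12 | (2R,3S)-2-[(1Z,3S)-2-methyl-3-(triethylsilyloxy)hexa-1,5-dien-1-yl]-5-oxooxolane-3-carbaldehyde | O=C1C[C@H](C=O)[C@@H](/C=C(/C)[C@@H](O[Si](CC)(CC)CC)CC=C)O1 | intermediate
13 | (4R,5R)-4-[(1R)-1-hydroxy-3-methylbut-3-en-1-yl]-5-[(1Z,3S)-2-methyl-3-(triethylsilyloxy)hexa-1,5-dien-1-yl]oxolan-2-one | O=C1C[C@H]([C@H](O)CC(C)=C)[C@@H](/C=C(/C)[C@@H](O[Si](CC)(CC)CC)CC=C)O1 | intermediate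
14 | 3-[(dimethylamino)methyl] derivative of 13 (Mannich base, both C3 epimers of the oxolanone) | O=C1C(CN(C)C)[C@H]([C@H](O)CC(C)=C)[C@@H](/C=C(/C)[C@@H](O[Si](CC)(CC)CC)CC=C)O1 | intermediate
15 | N,N,N-trimethylammonium iodide of 14 (methiodide) | O=C1C(C[N+](C)(C)C)[C@H]([C@H](O)CC(C)=C)[C@@H](/C=C(/C)[C@@H](O[Si](CC)(CC)CC)CC=C)O1.[I-] | intermediate
16 | (4R,5R)-4-[(1R)-1-hydroxy-3-methylbut-3-en-1-yl]-3-methylidene-5-[(1Z,3S)-2-methyl-3-(triethylsilyloxy)hexa-1,5-dien-1-yl]oxolan-2-one | O=C1C(=C)[C@H]([C@H](O)CC(C)=C)[C@@H](/C=C(/C)[C@@H](O[Si](CC)(CC)CC)CC=C)O1 | intermediate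
17 | (E)-2-methylbut-2-en-1-ol (tiglyl alcohol) | C/C=C(\C)CO | starting material
18 | [(2R,3R)-2,3-dimethyloxiran-2-yl]methanol | OC[C@@]1(C)O[C@@H]1C | intermediate
19 | (2S,3R)-2,3-dimethyloxirane-2-carboxylic acid | OC(=O)[C@@]1(C)O[C@@H]1C | intermediate
20 | (1R)-3-methyl-1-{(2R,3R)-4-methylidene-2-[(1Z,3S)-2-methyl-3-(triethylsilyloxy)hexa-1,5-dien-1-yl]-5-oxooxolan-3-yl}but-3-en-1-yl (2S,3R)-2,3-dimethyloxirane-2-carboxylate | O=C1C(=C)[C@H]([C@H](OC(=O)[C@@]2(C)O[C@@H]2C)CC(C)=C)[C@@H](/C=C(/C)[C@@H](O[Si](CC)(CC)CC)CC=C)O1 | intermediate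
21 | (1R)-1-{(2R,3R)-2-[(1Z,3S)-3-hydroxy-2-methylhexa-1,5-dien-1-yl]-4-methylidene-5-oxooxolan-3-yl}-3-methylbut-3-en-1-yl (2S,3R)-2,3-dimethyloxirane-2-carboxylate | O=C1C(=C)[C@H]([C@H](OC(=O)[C@@]2(C)O[C@@H]2C)CC(C)=C)[C@@H](/C=C(/C)[C@@H](O)CC=C)O1 | intermediate
22 | (1R)-3-methyl-1-{(2R,3R)-4-methylidene-2-[(1Z,3S)-2-methyl-3-(3-methylbutanoyloxy)hexa-1,5-dien-1-yl]-5-oxooxolan-3-yl}but-3-en-1-yl (2S,3R)-2,3-dimethyloxirane-2-carboxylate (seco diester) | O=C1C(=C)[C@H]([C@H](OC(=O)[C@@]2(C)O[C@@H]2C)CC(C)=C)[C@@H](/C=C(/C)[C@@H](OC(=O)CC(C)C)CC=C)O1 | intermediate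
23 | (3S,6R,7R,8R)-(1(10)Z,4Z)-3β-(3-methylbutanoyloxy)-8β-[(2S,3R)-2,3-dimethyloxirane-2-carbonyloxy]germacra-1(10),4,11(13)-trien-12,6α-olide | C=C1C(=O)O[C@@H]2/C=C(/C)[C@@H](OC(=O)CC(C)C)C/C=C(/C)C[C@@H](OC(=O)[C@@]3(C)O[C@@H]3C)[C@@H]12 | intermediate
24 | (1S,10R)-1α,10α-dihydroxy derivative of 23 (cis-diol at C1/C10, 4Z and 11(13) olefins kept) | C=C1C(=O)O[C@@H]2/C=C(/C)[C@@H](OC(=O)CC(C)C)C[C@H](O)[C@@](O)(C)C[C@@H](OC(=O)[C@@]3(C)O[C@@H]3C)[C@@H]12 | intermediate
25 | 1-O-methanesulfonate of 24, (1S,10R) | C=C1C(=O)O[C@@H]2/C=C(/C)[C@@H](OC(=O)CC(C)C)C[C@H](OS(C)(=O)=O)[C@@](O)(C)C[C@@H](OC(=O)[C@@]3(C)O[C@@H]3C)[C@@H]12 | intermediate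
26 | CNP0167461.3: (1R,3S,6R,7R,8R,10R)-1β,10α-epoxy-3β-(3-methylbutanoyloxy)-8β-[(2S,3R)-2,3-dimethyloxirane-2-carbonyloxy]germacra-4Z,11(13)-dien-12,6α-olide | C=C1C(=O)O[C@@H]2/C=C(/C)[C@@H](OC(=O)CC(C)C)C[C@H]3O[C@]3(C)C[C@@H](OC(=O)[C@@]3(C)O[C@@H]3C)[C@@H]12 | target

Total step count: 18 steps. Longest linear sequence: 15 steps (steps 1–4, 6–10 and 13–18).

Steps most likely to fail

1. Step 16 (key step). The ring may close with the opposite E geometry at C1=C10, alone or mixed with 23, because the closure is kinetically controlled; intermolecular metathesis also competes. Fallback, setting out from 22 and returning at 26: the E-configured macrocycle F1 from the same high-dilution closure is separated and carried on in its own right. Its C1=C10 bond is epoxidised directly with dimethyldioxirane (acetone, −20 °C). Oxygen transfer to the exposed outer face of the E-cyclodecene is a stereospecific syn addition and should give the trans 1β,10α-epoxide 26 in one operation, so either olefin isomer of the ring leads to the target.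

2. Step 17. Osmylation may show poor facial selectivity; attack on the β face would give the (1R,10S) diol, which closes to the wrong trans epoxide. Fallback, setting out from 23 and returning at 26: the olefin geometry is inverted, which makes the face of the first oxidation irrelevant. Dimethyldioxirane gives the cis epoxide F2 (either facial isomer serves; the β isomer is listed). Dilute HClO4 in THF/H2O at 0 °C opens it with inversion at C10 to the anti diol F3. Thiocarbonyldiimidazole (DMAP, toluene, 80 °C) gives the cyclic thiocarbonate F4. Corey–Winter syn elimination with 1,3-dimethyl-2-phenyl-1,3,2-diazaphospholidine at 40 °C gives the E macrocycle F1, which dimethyldioxirane epoxidises from the outer face to 26.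

3. Step 10. Under the dianion conditions the C8 alkoxide may translactonise onto C12 (6,12- to 8,12-olide) or the C-alkylation may stay incomplete. Fallback, setting out from 13 and returning at 16: the hydroxyl is masked before enolisation. Me3SiCl and imidazole (CH2Cl2, 0 °C) give the trimethylsilyl ether F5. LiN(iPr)2 (1.1 equiv) and [CH2=NMe2]I give the Mannich base F6, MeI gives the ammonium iodide F7, and NaHCO3 gives the α-methylene lactone F8. Citric acid in MeOH at 0 °C then removes the trimethylsilyl group while the secondary triethylsilyl ether stays, which returns 16.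

Further compounds

F1 | step 16 | (1(10)E,4Z) isomer of 23 (E-configured ten-membered triene lactone) | C=C1C(=O)O[C@@H]2/C=C(/C)[C@@H](OC(=O)CC(C)C)C/C=C(\C)C[C@@H](OC(=O)[C@@]3(C)O[C@@H]3C)[C@@H]12
F2 | step 17 | (1R,10S)-1β,10β-epoxide of 23 (cis epoxide) | C=C1C(=O)O[C@@H]2/C=C(/C)[C@@H](OC(=O)CC(C)C)C[C@H]3O[C@@]3(C)C[C@@H](OC(=O)[C@@]3(C)O[C@@H]3C)[C@@H]12
F3 | step 17 | (1R,10R)-1β,10α-diol (anti diol from F2) | C=C1C(=O)O[C@@H]2/C=C(/C)[C@@H](OC(=O)CC(C)C)C[C@@H](O)[C@@](O)(C)C[C@@H](OC(=O)[C@@]3(C)O[C@@H]3C)[C@@H]12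
F4 | step 17 | cyclic 1,10-thiocarbonate of F3 | C=C1C(=O)O[C@@H]2/C=C(/C)[C@@H](OC(=O)CC(C)C)C[C@H]3OC(=S)O[C@]3(C)C[C@@H](OC(=O)[C@@]4(C)O[C@@H]4C)[C@@H]12
F5 | step 10 | trimethylsilyl ether of 13 at the C8 hydroxyl | O=C1C[C@H]([C@H](O[Si](C)(C)C)CC(C)=C)[C@@H](/C=C(/C)[C@@H](O[Si](CC)(CC)CC)CC=C)O1
F6 | step 10 | 3-[(dimethylamino)methyl] derivative of F5 (Mannich base, both epimers) | O=C1C(CN(C)C)[C@H]([C@H](O[Si](C)(C)C)CC(C)=C)[C@@H](/C=C(/C)[C@@H](O[Si](CC)(CC)CC)CC=C)O1
F7 | step 10 | N,N,N-trimethylammonium iodide of F6 | O=C1C(C[N+](C)(C)C)[C@H]([C@H](O[Si](C)(C)C)CC(C)=C)[C@@H](/C=C(/C)[C@@H](O[Si](CC)(CC)CC)CC=C)O1.[I-]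
F8 | step 10 | trimethylsilyl ether of 16 at the C8 hydroxyl | O=C1C(=C)[C@H]([C@H](O[Si](C)(C)C)CC(C)=C)[C@@H](/C=C(/C)[C@@H](O[Si](CC)(CC)CC)CC=C)O1
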